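**Retrosynthetic overview**
1. The bond from the chain CH2 to pyrrole C5 is cut. One half is a nonadecyl radical, released from the C20 fatty acid arachidic acid by loss of CO2. The other is a 2-formylpyrrole whose aldehyde is held as its dimethyliminium salt. Both carbons are donor sites by nature, so the union rests on polarity reversal at C5 plus a radical.
2. Enabling feature: the conjugated path N1–C5=C4–C3=C2–CHO of the pyrrole ring. With the formyl carbon as CH=NMe2(+), the ring is a 1-azafulvenium cation with the resonance form N1(+)=C5. C5–H then behaves towards a nucleophilic alkyl radical like C2–H of a pyridinium ion (the same salt is known to divert electrophiles from C5 to C4).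
3. The iminium salt is cut at C2–CH to pyrrole and the Vilsmeier reagent. It serves as both activating group and masked aldehyde, and hydrolysis in the work-up of the key step removes it.
4. No ring is formed (the pyrrole ring is bought), N–H stays free throughout, and the target has no stereocentre.

Key step: step 3

**Step 1**
Reactants: 1 arachidic acid (eicosanoic acid); 2 N-hydroxyphthalimide
Product: 3 1,3-dioxoisoindolin-2-yl eicosanoate (redox-active ester)
Conditions: DIC, DMAP (cat.), CH2Cl2, 0 °C to rt
Reagents that add atoms: none
Why: Steglich-type carbodiimide esterification, in which DIC activates the acid as its O-acylisourea and DMAP relays the acyl group to the acidic N–OH of 2, with no other functional group present to interfere.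

**Step 2**
Reactants: 4 1H-pyrrole; 5 (chloromethylene)dimethyliminium chloride (Vilsmeier reagent)
Product: 6 N,N-dimethyl-1-(1H-pyrrol-2-yl)methaniminium chloride
Conditions: slow addition of 4 to 5, CH2Cl2, 0 °C to rt, N2; dry Et2O, filtration under N2
Reagents that add atoms: none
Why: This is the first half of a Vilsmeier–Haack formylation, in which the chloroiminium ion attacks the most nucleophilic α-position (C2) of pyrrole, loss of HCl gives the resonance-stabilised and deactivated (hence mono-substituted) salt, and omitting the aqueous work-up keeps the formyl carbon at the iminium stage.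

**Step 3**
Reactants: 3 1,3-dioxoisoindolin-2-yl eicosanoate; 6 N,N-dimethyl-1-(1H-pyrrol-2-yl)methaniminium chloride
Product: 8 5-nonadecyl-1H-pyrrole-2-carbaldehyde, via 5-nonadecyl iminium chloride 7 (not isolated)
Conditions: 6 (2 equiv), fac-Ir(ppy)3 (1 mol %), dry degassed MeCN/CH2Cl2 (1:1), blue LEDs (450 nm), rt, Ar; then aq. NaOAc, 40 °C
Reagents that add atoms: water, O
Why: Proposed new method: excited fac-Ir(ppy)3 transfers one electron to the N-(acyloxy)phthalimide 3, whose radical anion breaks at N–O and loses CO2 to give the nucleophilic primary nonadecyl radical, and this radical adds to C5 of the 1-azafulvenium cation of 6, the carbon that is iminium-like in the resonance form N1(+)=C5–C4=C3–C2=CH–NMe2. The delocalised radical cation gives its C5 proton to the phthalimide anion, the resulting (pyrrol-2-yl)(dimethylamino)methyl radical is oxidised by Ir(IV) (or by a further molecule of 3 in a chain) to the aromatic iminium salt 7, and aqueous sodium acetate then hydrolyses 7 to aldehyde 8, so the sequence is redox neutral and needs no external base or oxidant. The closest known reaction types are the photoredox decarboxylative Minisci alkylation of protonated azines with N-(acyloxy)phthalimides and the oxidative radical alkylation of 2-acylpyrroles at C5 with xanthates and a peroxide, and what is new is a pyrrole iminium salt as acceptor for an unstabilised alkyl radical. The step needs site selectivity for C5 over C3 and over the exocyclic iminium carbon: attack at C5 gives the most extended radical cation (spin over C4, C2 and the NMe2 nitrogen, with N1 next to C2), C3 is shielded by the neighbouring CH=NMe2 group, and addition to the iminium carbon gives a localised aminium radical cation that finds no reductant or hydrogen donor and should revert. No ring is closed and no stereocentre is formed. The excess of 6 should keep capture of the radical faster than hydrogen abstraction from the medium and should suppress a second alkylation of 7.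

**Compound list**
1 | arachidic acid (eicosanoic acid) | CCCCCCCCCCCCCCCCCCCC(=O)O | starting material
2 | N-hydroxyphthalimide | O=C1c2ccccc2C(=O)N1O | starting material
3 | 1,3-dioxoisoindolin-2-yl eicosanoate | CCCCCCCCCCCCCCCCCCCC(=O)ON1C(=O)c2ccccc2C1=O | intermediate
4 | 1H-pyrrole | c1cc[nH]c1 | starting material
5 | (chloromethylene)dimethyliminium chloride | C[N+](C)=CCl.[Cl-] | starting material
6 | N,N-dimethyl-1-(1H-pyrrol-2-yl)methaniminium chloride | C[N+](C)=Cc1ccc[nH]1.[Cl-] | intermediate
7 | N,N-dimethyl-1-(5-nonadecyl-1H-pyrrol-2-yl)methaniminium chloride (not isolated) | CCCCCCCCCCCCCCCCCCCc1ccc(C=[N+](C)C)[nH]1.[Cl-] | intermediate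
8 | 5-nonadecyl-1H-pyrrole-2-carbaldehyde | CCCCCCCCCCCCCCCCCCCc1ccc(C=O)[nH]1 | target

Total step count: 3. Longest linear sequence: 2 steps (1 → 3 → 8 or 4 → 6 → 8).

**Steps most likely to fail**

Step 3 (bears the label "Proposed new method:").
- What may go wrong: capture of the unstabilised primary radical by the cation may be too slow. Hydrogen abstraction from the medium, attack at C3 or at the exocyclic iminium carbon, or unproductive electron transfer to the salt could then take over.
- Fallback: it uses known chemistry and forms the same bond with normal polarity. It sets out from 6 and comes back at 8.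
- Cold aqueous NaOH frees 6-(dimethylamino)-1-azafulvene from 6. This dimerises head to tail to 5,10-bis(dimethylamino)-5H,10H-dipyrrolo[1,2-a:1',2'-d]pyrazine F1, whose temporary central ring masks N–H and CHO of both halves. The configuration at the two aminal carbons is of no consequence.
- t-BuLi (THF, −15 °C) should lithiate both free α-positions to the 3,8-dilithio dimer F2.
- Commercial 1-bromononadecane (CCCCCCCCCCCCCCCCCCCBr, THF/DMPU) should alkylate F2 by SN2 to the 3,8-dinonadecyl dimer F3.
- Aqueous NaOAc at reflux should hydrolyse F3 to two molecules of 8.

Step 2.
- What may go wrong: the hygroscopic chloride may take up moisture and hydrolyse during filtration and storage, or the liberated HCl may cause acid-induced oligomerisation of pyrrole.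
- Fallback: it builds the C=N bond by condensation from the purified aldehyde. It sets out from 4 and comes back at 8.
- 4 and 5 are combined as before, but the mixture is hydrolysed at once with aqueous NaOAc (complete Vilsmeier–Haack formylation) to robust, crystalline 1H-pyrrole-2-carbaldehyde F4.
- After purification, F4 is condensed with dimethylammonium tetrafluoroborate (EtOH, molecular sieves, reflux). This should give the non-hygroscopic N,N-dimethyl-1-(1H-pyrrol-2-yl)methaniminium tetrafluoroborate F5.
- F5 takes the place of 6 under the conditions of step 3. It passes through the 5-nonadecyl iminium tetrafluoroborate F6 and should give 8 after the same hydrolysis.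

Step 1.
- What may go wrong: O→N acyl shift in the O-acylisourea (N-acylurea formation), favoured by the low solubility of the C20 acid, and loss of the active ester by hydrolysis on silica gel.
- Fallback: it sets out from 1 and comes back at 3.
- Oxalyl chloride with catalytic DMF in CH2Cl2 converts 1 into eicosanoyl chloride F7.
- F7 acylates 2 in the presence of Et3N (CH2Cl2, 0 °C) to 3, which is purified by recrystallisation instead of chromatography.

**Further compounds**
F1 | step 3 | 5,10-bis(dimethylamino)-5H,10H-dipyrrolo[1,2-a:1',2'-d]pyrazine | CN(C)C1c2cccn2C(N(C)C)c2cccn21
F2 | step 3 | 3,8-dilithio-5,10-bis(dimethylamino)-5H,10H-dipyrrolo[1,2-a:1',2'-d]pyrazine | CN(C)C1c2ccc([Li])n2C(N(C)C)c2ccc([Li])n21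
F3 | step 3 | 5,10-bis(dimethylamino)-3,8-dinonadecyl-5H,10H-dipyrrolo[1,2-a:1',2'-d]pyrazine | CCCCCCCCCCCCCCCCCCCc1ccc2n1C(N(C)C)c1ccc(CCCCCCCCCCCCCCCCCCC)n1C2N(C)C
F4 | step 2 | 1H-pyrrole-2-carbaldehyde | O=Cc1ccc[nH]1
F5 | step 2 | N,N-dimethyl-1-(1H-pyrrol-2-yl)methaniminium tetrafluoroborate | C[N+](C)=Cc1ccc[nH]1.F[B-](F)(F)F
F6 | step 2 | N,N-dimethyl-1-(5-nonadecyl-1H-pyrrol-2-yl)methaniminium tetrafluoroborate | CCCCCCCCCCCCCCCCCCCc1ccc(C=[N+](C)C)[nH]1.F[B-](F)(F)F
F7 | step 1 | eicosanoyl chloride | CCCCCCCCCCCCCCCCCCCC(=O)Cl
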